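## Retrosynthetic overview

1. The acid comes from its methyl ester; the ring ethyl group on the cyclohexene comes from Negishi coupling of an enol triflate made from a trans-fused bicyclic diketone.
2. The cyclopentanone is closed last, by oxidative coupling of two ketone enolates of a monocyclic 1,5-diketone; ring fusion and both ketone α-centres are then set by equilibration.
3. The styryl-bearing quaternary carbon comes from cuprate addition to a 3-ethylcyclohexenone whose side chain was attached by Mukaiyama–Michael addition.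
4. Key step: catalytic asymmetric conjugate ethylation desymmetrizes a prochiral 4-ethyl-4-(methoxycarbonyl)cyclohexa-2,5-dienone. It is the only source of absolute configuration; its temporary stereocentre relays to the ring fusion and is then erased.
5. The dienone (the six-membered ring of the target) comes from methyl benzoate by Birch reductive ethylation and bis-allylic oxidation. Ring order: six-membered ring first (from the arene), five-membered ring last.

Locants in the Why lines are those of the target (1H-indene numbering): C1 (ethyl), C2 (ketone), C3 (methyl), C3a, C4 (ethyl and carboxyl), C5 (ethyl and styryl), C6, C7 (ring ethyl), C7a.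

Assumption: the sense of induction of the copper–phosphoramidite catalyst in step 3 is taken from related 4,4-disubstituted dienones; if it proves opposite, the enantiomeric ligand is used.

## Route

Step 1
Reactants: 1 methyl benzoate
Product: 3 methyl 1-ethylcyclohexa-2,5-diene-1-carboxylate, via lithium ester dienolate 2 (not isolated)
Conditions: Li, NH3(l)/THF, t-BuOH (1 equiv), −78 °C; then EtI, −78 °C → rt
Reagents that add atoms: iodoethane, CCI
Why: Birch reduction–alkylation: Li/NH3 reduces the benzoate to the cross-conjugated ester dienolate, which is C-ethylated at the ipso carbon, turning the arene into a 1,1-disubstituted cyclohexa-2,5-diene whose quaternary carbon is the future C4 (no stereocentre yet).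

Step 2
Reactants: 3 methyl 1-ethylcyclohexa-2,5-diene-1-carboxylate
Product: 4 methyl 1-ethyl-4-oxocyclohexa-2,5-diene-1-carboxylate
Conditions: t-BuOOH (70% aq, 5 equiv), Rh2(C6H10NO)4 [dirhodium tetrakis(caprolactamate), 1 mol%], K2CO3, CH2Cl2, rt
Reagents that add atoms: tert-butyl hydroperoxide, CC(C)(C)OO
Why: Rhodium-catalysed allylic oxidation of the doubly allylic CH2 gives the mirror-symmetric, prochiral cross-conjugated dienone (its carbonyl is the future C7); the quaternary carbon blocks aromatization.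

Step 3
Reactants: 4 methyl 1-ethyl-4-oxocyclohexa-2,5-diene-1-carboxylate
Product: 6 methyl (1R,5S,6R)-1,6-diethyl-4-oxo-5-(phenylselanyl)cyclohex-2-ene-1-carboxylate, via ethylzinc enolate 5 (not isolated)
Conditions: Et2Zn (1.5 equiv), Cu(OTf)2 (2 mol%), (R,S,S)-phosphoramidite L [from (R)-1,1′-bi-2-naphthol and bis((S)-1-phenylethyl)amine, 4 mol%], toluene, −25 °C; then PhSeBr, THF, −78 → 0 °C
Reagents that add atoms: diethylzinc, CC[Zn]CC; phenylselanyl bromide, Br[Se]c1ccccc1
Why: Copper–phosphoramidite-catalysed asymmetric conjugate addition desymmetrizes the dienone: the catalyst selects one enantiotopic enone arm and face, the ethyl group enters syn to the smaller, electron-poor ester (which fixes the configuration of C4), and the zinc enolate is selenenylated anti to the new ethyl group (electrophilic α-selenenylation).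

Step 4
Reactants: 7 hex-1-en-3-one
Product: 8 triethyl{[(2Z)-hex-2-en-3-yl]oxy}silane
Conditions: Et3SiH, RhCl(PPh3)3 (0.5 mol%), toluene, 60 °C
Reagents that add atoms: triethylsilane, CC[SiH](CC)CC
Why: Rhodium-catalysed 1,4-hydrosilylation of the vinyl ketone gives the silyl enol ether regiospecifically on the former vinyl side, the carbon that becomes C3 with its methyl group.

Step 5
Reactants: 6 methyl (1R,5S,6R)-1,6-diethyl-4-oxo-5-(phenylselanyl)cyclohex-2-ene-1-carboxylate; 8 triethyl{[(2Z)-hex-2-en-3-yl]oxy}silane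
Product: 12 methyl (1R,6R)-1,2-diethyl-4-oxo-6-(3-oxohexan-2-yl)cyclohex-2-ene-1-carboxylate (both side-chain epimers), via silyl enol ether adduct 9 (not isolated), via seleno diketone 10 (not isolated), via selenoxide 11 (not isolated)
Conditions: Tf2NH (5 mol%), CH2Cl2, −78 °C; 1 M HCl, THF, 0 °C; then H2O2 (30%), pyridine, CH2Cl2, 0 °C → rt
Reagents that add atoms: none
Why: Mukaiyama–Michael addition to the remaining enone occurs axially, trans to the temporary C5 ethyl group and anti to the pseudo-axial ester (3,5-trans rule), which places the side chain at C3a cis to the C4 ethyl group; selenoxide syn-elimination then restores the C5=C6 enone and erases the temporary C5–H centre.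

Step 6
Reactants: 12 methyl (1R,6R)-1,2-diethyl-4-oxo-6-(3-oxohexan-2-yl)cyclohex-2-ene-1-carboxylate; 13 (E)-(2-bromoethenyl)benzene
Product: 17 methyl (1R,2R,6R)-1,2-diethyl-4-oxo-6-(3-oxohexan-2-yl)-2-[(E)-2-phenylethenyl]cyclohexane-1-carboxylate, via (E)-styryllithium 14 (not isolated), via lithium distyrylcuprate 15 (not isolated), via trimethylsilyl enol ether 16 (not isolated)
Conditions: 13, t-BuLi (2 equiv), Et2O, −78 °C; CuI (0.5 equiv); then 12, TMSCl, THF, −78 → −30 °C; 1 M HCl
Reagents that add atoms: none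
Why: TMSCl-accelerated organocuprate conjugate addition builds the C5 quaternary centre next to C4, the styryl group entering axially, trans to the C3a side chain and anti to the pseudo-axial C4 ethyl group, so the two ethyl groups end up cis and the styryl group cis to the ester; immediate O-silylation stops the enolate from attacking the side-chain ketone.

Step 7
Reactants: 17 methyl (1R,2R,6R)-1,2-diethyl-4-oxo-6-(3-oxohexan-2-yl)-2-[(E)-2-phenylethenyl]cyclohexane-1-carboxylate
Product: 20 methyl (1S,3S,3aS,4R,5R,7aR)-1,4,5-triethyl-3-methyl-2,7-dioxo-5-[(E)-2-phenylethenyl]octahydro-1H-indene-4-carboxylate, via dilithium bis-enolate 18 (not isolated), via cis-fused diketone 19 (not isolated)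
Conditions: LiN(iPr)2 (2.2 equiv), THF, −78 °C; Fe(acac)3 (2.2 equiv), −78 °C → rt; then DBU, CH2Cl2, rt
Reagents that add atoms: none
Why: Intramolecular oxidative enolate coupling (kinetic enolates at the two less hindered methylenes, one-electron oxidant) forms the C1–C7a bond and closes the cyclopentanone, and DBU then equilibrates C7a, C1 and C3 to the trans-fused all-equatorial isomer, the only one free of 1,3-diaxial strain against the two adjacent quaternary carbons.

Step 8
Reactants: 20 methyl (1S,3S,3aS,4R,5R,7aR)-1,4,5-triethyl-3-methyl-2,7-dioxo-5-[(E)-2-phenylethenyl]octahydro-1H-indene-4-carboxylate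
Product: 22 methyl (1S,3S,3aR,4R,5S,7aR)-1,4,5-triethyl-3-methyl-2-oxo-5-[(E)-2-phenylethenyl]-7-{[(trifluoromethyl)sulfonyl]oxy}-2,3,3a,4,5,7a-hexahydro-1H-indene-4-carboxylate, via potassium enolate 21 (not isolated)
Conditions: KN(SiMe3)2 (1.05 equiv), THF, −78 °C; then N-(5-chloropyridin-2-yl)triflimide, −78 → 0 °C
Reagents that add atoms: N-(5-chloropyridin-2-yl)-1,1,1-trifluoro-N-[(trifluoromethyl)sulfonyl]methanesulfonamide, FC(F)(F)S(=O)(=O)N(c1ccc(Cl)cn1)S(=O)(=O)C(F)(F)F
Why: Kinetic deprotonation at C6, the only α-methylene left in the molecule, followed by O-triflation gives the C6=C7 enol triflate and leaves the methine α-centres untouched (the changed descriptors at C3a and C5 are only a change in CIP priority).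

Step 9
Reactants: 22 the enol triflate from step 8
Product: 23 methyl (1S,3S,3aR,4R,5S,7aR)-1,4,5,7-tetraethyl-3-methyl-2-oxo-5-[(E)-2-phenylethenyl]-2,3,3a,4,5,7a-hexahydro-1H-indene-4-carboxylate
Conditions: Et2Zn (2 equiv), Pd(dppf)Cl2 (5 mol%), THF, 50 °C
Reagents that add atoms: diethylzinc, CC[Zn]CC
Why: Negishi cross-coupling of the enol triflate installs the C7 ethyl group with the C6=C7 double bond already in place; diethylzinc does not add to the hindered ketone and no stereocentre is touched.

Step 10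
Reactants: 23 the methyl ester from step 9
Product: 25 (1S,3S,3aR,4R,5S,7aR)-1,4,5,7-tetraethyl-3-methyl-2-oxo-5-[(E)-2-phenylethenyl]-2,3,3a,4,5,7a-hexahydro-1H-indene-4-carboxylic acid, via lithium carboxylate 24 (not isolated)
Conditions: LiSPr, HMPA, rt; then 1 M HCl
Reagents that add atoms: none
Why: SN2 dealkylation by thiolate attacks the methyl carbon and so frees the acid despite the two neighbouring quaternary carbons; the ketone α-centres are already the thermodynamic ones and the alkenes see no acid strong enough to lactonize them.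

## Compound list

1 | methyl benzoate | COC(=O)c1ccccc1 | starting material
2 | lithium ester dienolate, lithium (cyclohexa-2,5-dien-1-ylidene)(methoxy)methanolate | [Li]OC(OC)=C1C=CCC=C1 | intermediate
3 | methyl 1-ethylcyclohexa-2,5-diene-1-carboxylate | CCC1(C(=O)OC)C=CCC=C1 | intermediate
4 | methyl 1-ethyl-4-oxocyclohexa-2,5-diene-1-carboxylate | CCC1(C(=O)OC)C=CC(=O)C=C1 | intermediate
5 | ethylzinc enolate of the conjugate adduct (new ethyl group cis to the ester) | CC[Zn]OC1=C[C@H](CC)[C@](CC)(C(=O)OC)C=C1 | intermediate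
6 | methyl (1R,5S,6R)-1,6-diethyl-4-oxo-5-(phenylselanyl)cyclohex-2-ene-1-carboxylate | O=C1[C@@H]([Se]c2ccccc2)[C@H](CC)[C@](CC)(C(=O)OC)C=C1 | intermediate
7 | hex-1-en-3-one | C=CC(=O)CCC | starting material
8 | triethyl{[(2Z)-hex-2-en-3-yl]oxy}silane | C/C=C(\O[Si](CC)(CC)CC)CCC | intermediate
9 | triethylsilyl enol ether of 10 (enol ether towards the unsubstituted ring carbon; side-chain epimers) | CC[Si](CC)(CC)OC1=C[C@H](C(C)C(=O)CCC)[C@@](CC)(C(=O)OC)[C@@H](CC)[C@@H]1[Se]c1ccccc1 | intermediate
10 | methyl (1R,2R,3S,6R)-1,2-diethyl-4-oxo-6-(3-oxohexan-2-yl)-3-(phenylselanyl)cyclohexane-1-carboxylate (side-chain epimers) | O=C1C[C@H](C(C)C(=O)CCC)[C@@](CC)(C(=O)OC)[C@@H](CC)[C@@H]1[Se]c1ccccc1 | intermediate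
11 | selenoxide of 10 | O=C1C[C@H](C(C)C(=O)CCC)[C@@](CC)(C(=O)OC)[C@@H](CC)[C@@H]1[Se](=O)c1ccccc1 | intermediate
12 | methyl (1R,6R)-1,2-diethyl-4-oxo-6-(3-oxohexan-2-yl)cyclohex-2-ene-1-carboxylate (side-chain epimers) | O=C1C[C@H](C(C)C(=O)CCC)[C@@](CC)(C(=O)OC)C(CC)=C1 | intermediate
13 | (E)-(2-bromoethenyl)benzene | Br/C=C/c1ccccc1 | starting material
14 | (E)-styryllithium | [Li]/C=C/c1ccccc1 | intermediate
15 | lithium di[(E)-2-phenylethenyl]cuprate | [Li+].[Cu-](/C=C/c1ccccc1)/C=C/c1ccccc1 | intermediate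
16 | trimethylsilyl enol ether of 17 (enol ether towards the quaternary styryl carbon) | C[Si](C)(C)OC1=C[C@@](/C=C/c2ccccc2)(CC)[C@](CC)(C(=O)OC)[C@@H](C(C)C(=O)CCC)C1 | intermediate
17 | methyl (1R,2R,6R)-1,2-diethyl-4-oxo-6-(3-oxohexan-2-yl)-2-[(E)-2-phenylethenyl]cyclohexane-1-carboxylate (side-chain epimers) | O=C1C[C@H](C(C)C(=O)CCC)[C@@](CC)(C(=O)OC)[C@](/C=C/c2ccccc2)(CC)C1 | intermediate
18 | dilithium bis-enolate of 17 (ring enolate away from the quaternary carbon, side-chain enolate towards the propyl CH2) | [Li]OC1=C[C@H](C(C)C(O[Li])=CCC)[C@@](CC)(C(=O)OC)[C@](/C=C/c2ccccc2)(CC)C1 | intermediate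
19 | cis-fused diketone, the C7a epimer of 20 with C1 and C3 not yet equilibrated | O=C1C[C@@](/C=C/c2ccccc2)(CC)[C@](CC)(C(=O)OC)[C@@H]2[C@H]1C(CC)C(=O)C2C | intermediate
20 | methyl (1S,3S,3aS,4R,5R,7aR)-1,4,5-triethyl-3-methyl-2,7-dioxo-5-[(E)-2-phenylethenyl]octahydro-1H-indene-4-carboxylate | O=C1C[C@@](/C=C/c2ccccc2)(CC)[C@](CC)(C(=O)OC)[C@@H]2[C@@H]1[C@H](CC)C(=O)[C@H]2C | intermediate
21 | potassium enolate of 20 (C6=C7 enolate) | [K]OC1=C[C@@](/C=C/c2ccccc2)(CC)[C@](CC)(C(=O)OC)[C@@H]2[C@@H]1[C@H](CC)C(=O)[C@H]2C | intermediate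
22 | methyl (1S,3S,3aR,4R,5S,7aR)-1,4,5-triethyl-3-methyl-2-oxo-5-[(E)-2-phenylethenyl]-7-{[(trifluoromethyl)sulfonyl]oxy}-2,3,3a,4,5,7a-hexahydro-1H-indene-4-carboxylate | O=S(=O)(OC1=C[C@@](/C=C/c2ccccc2)(CC)[C@](CC)(C(=O)OC)[C@@H]2[C@@H]1[C@H](CC)C(=O)[C@H]2C)C(F)(F)F | intermediate
23 | methyl (1S,3S,3aR,4R,5S,7aR)-1,4,5,7-tetraethyl-3-methyl-2-oxo-5-[(E)-2-phenylethenyl]-2,3,3a,4,5,7a-hexahydro-1H-indene-4-carboxylate | CCC1=C[C@@](/C=C/c2ccccc2)(CC)[C@](CC)(C(=O)OC)[C@@H]2[C@@H]1[C@H](CC)C(=O)[C@H]2C | intermediate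
24 | lithium carboxylate of 25 | CCC1=C[C@@](/C=C/c2ccccc2)(CC)[C@](CC)(C(=O)[O-])[C@@H]2[C@@H]1[C@H](CC)C(=O)[C@H]2C.[Li+] | intermediate
25 | (1S,3S,3aR,4R,5S,7aR)-1,4,5,7-tetraethyl-3-methyl-2-oxo-5-[(E)-2-phenylethenyl]-2,3,3a,4,5,7a-hexahydro-1H-indene-4-carboxylic acid (CNP0324606.3) | CCC1=C[C@@](/C=C/c2ccccc2)(CC)[C@](CC)(C(=O)O)[C@@H]2[C@@H]1[C@H](CC)C(=O)[C@H]2C | target

## Step count and risks

Total step count: 10 (nine in the main line plus the preparation of 8 in step 4).
Longest linear sequence: 9 steps from methyl benzoate (steps 1, 2, 3, 5, 6, 7, 8, 9, 10).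

The three steps most likely to fail:

**Step 3 (desymmetrization).** The route needs the ethyl group to enter syn to the ester; if it enters anti, the relay in step 5 puts the side chain on the wrong face. The fallback sets out from 4 and comes back at 12, and uses the opposite facial preference. Silyl enol ether 8 is added first, in a Mukaiyama–Michael addition catalysed by a chiral oxazaborolidinium triflimide (from the appropriate antipode of the diphenylprolinol o-tolylboronate and Tf2NH, with Ph3PO, toluene, −40 °C, then 1 M HCl). This gives methyl (1S,6R)-1-ethyl-4-oxo-6-(3-oxohexan-2-yl)cyclohex-2-ene-1-carboxylate F1, with the side chain anti to the ester. Et2CuLi/TMSCl at −78 °C followed by Pd(OAc)2 and O2 in DMSO (Saegusa–Ito dehydrogenation of the silyl enol ether) then gives 12.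

**Step 6 (vicinal quaternary centres by cuprate addition).** The enone is β,β-disubstituted and flanked by a quaternary carbon, so the cuprate may not add. The fallback sets out from 12 and comes back at 17, and delivers a slimmer sp-carbon nucleophile instead. Conjugate alkynylation (PhC≡CLi, ZnBr2, TBSOTf, THF/Et2O, −40 °C, then 1 M HCl) gives methyl (1R,2R,6R)-1,2-diethyl-4-oxo-6-(3-oxohexan-2-yl)-2-(phenylethynyl)cyclohexane-1-carboxylate F2. Trans-hydrosilylation with (EtO)3SiH and [Cp*Ru(MeCN)3]PF6 gives methyl (1R,2R,6R)-1,2-diethyl-4-oxo-6-(3-oxohexan-2-yl)-2-[(Z)-2-phenyl-2-(triethoxysilyl)ethenyl]cyclohexane-1-carboxylate F3. Protodesilylation (Bu4NF, CuI, THF) then gives 17 with the (E)-alkene.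

**Step 7 (oxidative enolate coupling).** Dimerization, enolization towards the wrong methylene or simple recovery of 17 may win. The fallback sets out from 6 and comes back at 20, and closes the ring by aldol chemistry before the styryl group is added. Hexane-3,4-dione and DBU (CH2Cl2, rt) add to 6 by Michael addition, again trans to the temporary ethyl group, and the ring enolate closes onto the distal ketone. This gives methyl 1,4,5-triethyl-1-hydroxy-3-methyl-2,7-dioxo-6-(phenylselanyl)octahydro-1H-indene-4-carboxylate F4, with C3a, C4, C5 and C6 configured as in 10. H2O2/pyridine gives methyl 1,4,5-triethyl-1-hydroxy-3-methyl-2,7-dioxo-2,3,3a,4,7,7a-hexahydro-1H-indene-4-carboxylate F5. SmI2 (THF/MeOH, −78 °C) removes the tertiary α-ketol hydroxyl to give methyl 1,4,5-triethyl-3-methyl-2,7-dioxo-2,3,3a,4,7,7a-hexahydro-1H-indene-4-carboxylate F6. Cuprate 15 with TMSCl, acid work-up and DBU equilibration then give 20. In this variant the cuprate meets a bicyclic enone, so its facial outcome has to be checked.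

## Further compounds

F1 | step 3 | methyl (1S,6R)-1-ethyl-4-oxo-6-(3-oxohexan-2-yl)cyclohex-2-ene-1-carboxylate | O=C1C[C@H](C(C)C(=O)CCC)[C@@](CC)(C(=O)OC)C=C1
F2 | step 6 | methyl (1R,2R,6R)-1,2-diethyl-4-oxo-6-(3-oxohexan-2-yl)-2-(phenylethynyl)cyclohexane-1-carboxylate | O=C1C[C@H](C(C)C(=O)CCC)[C@@](CC)(C(=O)OC)[C@](C#Cc2ccccc2)(CC)C1
F3 | step 6 | methyl (1R,2R,6R)-1,2-diethyl-4-oxo-6-(3-oxohexan-2-yl)-2-[(Z)-2-phenyl-2-(triethoxysilyl)ethenyl]cyclohexane-1-carboxylate | O=C1C[C@H](C(C)C(=O)CCC)[C@@](CC)(C(=O)OC)[C@](/C=C(\[Si](OCC)(OCC)OCC)c2ccccc2)(CC)C1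
F4 | step 7 | methyl 1,4,5-triethyl-1-hydroxy-3-methyl-2,7-dioxo-6-(phenylselanyl)octahydro-1H-indene-4-carboxylate (C3a, C4, C5, C6 as in 10) | O=C1[C@@H]([Se]c2ccccc2)[C@H](CC)[C@](CC)(C(=O)OC)[C@@H]2C1C(O)(CC)C(=O)C2C
F5 | step 7 | methyl 1,4,5-triethyl-1-hydroxy-3-methyl-2,7-dioxo-2,3,3a,4,7,7a-hexahydro-1H-indene-4-carboxylate | O=C1C=C(CC)[C@](CC)(C(=O)OC)[C@@H]2C1C(O)(CC)C(=O)C2C
F6 | step 7 | methyl 1,4,5-triethyl-3-methyl-2,7-dioxo-2,3,3a,4,7,7a-hexahydro-1H-indene-4-carboxylate | O=C1C=C(CC)[C@](CC)(C(=O)OC)[C@@H]2C1C(CC)C(=O)C2C
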